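Temperature does not speed the steps here equally: the passing of target into isomer of the product B has an activation energy 46.0 kJ mol⁻¹ above that of target's making.

    partner + free catalyst → spent catalyst (k1 = 1.86 M⁻¹ s⁻¹, Ea1 = 54.0 kJ mol⁻¹)
    substrate + partner ⇌ target (K2 = 43.1 M⁻¹, k2 = 0.615 M⁻¹ s⁻¹, Ea2 = 39.0 kJ mol⁻¹, ΔH2 = −45.0 kJ mol⁻¹)
    target ⇌ isomer of the product B (K3 = 2.7, k3 = 0.00883 s⁻¹, Ea3 = 85.0 kJ mol⁻¹, ΔH3 = −37.0 kJ mol⁻¹)
    target + free catalyst ⇌ isomer of the product A + free catalyst, rate k4*[free catalyst]*[target] forward; the back reaction follows from the equilibrium constant (k4 = 3.10 M⁻¹ s⁻¹, Ea4 = 48.0 kJ mol⁻¹)
    substrate + partner ⇌ isomer of the product A (K5 = 140 M⁻¹, k5 = 0.142 M⁻¹ s⁻¹, Ea5 = 62.0 kJ mol⁻¹, ΔH5 = −4.00 kJ mol⁻¹)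
    (constants at 20 °C)

common to all: substrate 20 mM; partner 22.0 mM; free catalyst 3.0 mM; time 2.5 min

| flask | temperature |
|---|---|
| south-west | 5 °C |
| north-east | 20 °C |
| south-east | −10 °C |
| north-west | −25 °C |

- constants are those at 20 °C; use the activation energies and enthalpies for any other temperature

- the flask that comes out highest in amount of target, in percent of the substrate charged, or "all alike" when all lie within 1.5 percentage points (south-west / north-east / south-east / north-west / all alike)
- target at the end, in percent of the substrate charged, south-west
- target at the end, in percent of the substrate charged, north-east
- target at the end, in percent of the substrate charged, south-east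
- target at the end, in percent of the substrate charged, north-west

**The ceiling.** South-west and north-east look nearly the same: equal charges, 5 °C against 20 °C. Divide the rate at which target is made by the first-order constant with which it is lost, and time drops out. That loss constant adds three terms: target back to substrate + partner, target into isomer of the product B, and target into isomer of the product A, which carries c(free catalyst). Returns from the isomers are left out. For north-east at its charges the constant is 0.0324 s⁻¹, and the ceiling, 41.8 %, is the level of target, in percent of the substrate charged, at which making equals loss. The usual term is quasi-steady level.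

**Two flasks.** In south-west the constant is 0.00679 s⁻¹, a drop by a factor 4.77, while making drops by 2.37. So the south-west ceiling, 84.1 %, stands twice as high. The approach half-life, ln(2) over the constant, is 0.357 min in north-east and 1.70 min in south-west. Because north-east, with its constant at the charges, gets 7.00 half-lives in 2.5 min, its target should ride its ceiling down as substrate and partner go. South-west gets 1.47 and should still be climbing. With the charges held fixed, my rise to the ceiling gives 53.7 % and 41.4 %. Those charges do not stay, so I commit to the order alone: south-west above north-east.

**The forecast.** It gives 29 % for south-west, 15.2 % for north-east, 22.3 % for south-east and 9.8 % for north-west, and it names south-west: "So the intermediate temperature, 5 °C (south-west), wins." Its south-west and north-east figures lie well below my fixed-charge figures.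

**The result.** The simulation gives 29.5 %, 15.5 %, 22.1 % and 9.81 % in that order, with south-west highest, so the forecast holds. In north-east target went from 19.0 % at 1.25 min to 15.5 % at 2.50 min; at that end substrate stood at 48.4 %, partner at 39.9 % of its own charge and free catalyst at 3.46 % of its charge, and the ceiling reckoned from those end amounts, returns from the isomers still left out, is 11.2 %, below the target. In south-west target went from 23.1 % to 29.5 % over the same times, under an end ceiling of 37.1 %, and at the end it was still made 1.70 times faster than used up, each step taken net.

**Colder repeat.** Take south-west repeated at −20 °C. The constant is 5.11 × 10⁻⁴ s⁻¹, the half-life 22.6 min, and the ceiling 211 % lies above the charge, so the same rise gives 15.6 %. The simulated flask ends at 13.4 %, with 85.6 % of the substrate left.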